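Ring A is numbered from the butyryl carbon (C1) and ring B is primed from the bridge carbon. Ring A is disconnected at C2–C3, C4–C5 and C1–C2 into 1-methoxypropyne and a 3-siloxycyclobutenone that already carries ring B on its benzylic carbon and is unsubstituted at C4. The feature exploited is that the C3 methyl and the only O-methyl (C4) are neighbours, lying between oxygenated C2 and the bridge-bearing C5: they are the two alkyne carbons. One thermal cascade closes ring A as a pentasubstituted phenol, with C1 left open between a free hydroxyl and a silyl ether. The C1 butyryl and C5' acetyl groups are installed afterwards.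

Key step: step 8

Remark on the chemistry: the target is achiral, so no stereocentre has to be set; ketene gas is generated outside the flask (acetone pyrolysis) and is treated as a reagent.

Step 1
Reactants: 1 2-methylphloroglucinol
Product: 3 2,4,6-trihydroxy-3-methylbenzaldehyde, via iminium chloride 2 (not isolated)
Conditions: POCl3 (1.1 equiv), DMF (1.2 equiv), EtOAc, 0 °C → rt; then H2O, 50 °C
Reagents that add atoms: N,N-dimethylformamide CN(C)C=O; water O
Why: Vilsmeier–Haack formylation, in which the chloroiminium ion attacks one of the two equivalent free ring carbons and the iminium salt 2 that separates is deactivated towards a second attack, so hydrolysis should give the mono-aldehyde.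

Step 2
Reactants: 3 2,4,6-trihydroxy-3-methylbenzaldehyde
Product: 4 2,4,6-tris(benzyloxy)-3-methylbenzaldehyde
Conditions: BnBr (3.6 equiv), K2CO3, Bu4NI (cat.), DMF, 65 °C
Reagents that add atoms: benzyl bromide BrCc1ccccc1
Why: Williamson etherification, run after formylation because the carbonyl group lowers the carbon nucleophilicity of the ring, so the three phenoxides should alkylate on oxygen (the two hydrogen-bonded ones need the heat).

Step 3
Reactants: 4 2,4,6-tris(benzyloxy)-3-methylbenzaldehyde
Product: 5 2-[[2,4,6-tris(benzyloxy)-3-methylphenyl]methylidene]-1,3-dithiane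
Conditions: 2-(trimethylsilyl)-1,3-dithiane, n-BuLi, THF, −78 → 0 °C; then 4, −78 °C → rt
Reagents that add atoms: 2-(trimethylsilyl)-1,3-dithiane C[Si](C)(C)C1SCCCS1
Why: Peterson olefination, in which the silyl-stabilised dithiane anion adds irreversibly even to the hindered aldehyde and the β-silyl alkoxide eliminates lithium trimethylsilanolate to give the ketene dithioacetal.

Step 4
Reactants: 5 2-[[2,4,6-tris(benzyloxy)-3-methylphenyl]methylidene]-1,3-dithiane
Product: 6 methyl 2-[2,4,6-tris(benzyloxy)-3-methylphenyl]acetate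
Conditions: HgCl2 (2.2 equiv), MeOH–H2O (9:1), reflux
Reagents that add atoms: methanol CO; water O
Why: Thiophile-assisted solvolysis of a ketene dithioacetal, in which protonation at the benzylic carbon gives a dithianylium ion that methanol and water convert into the methyl ester while HgCl2 binds the dithiol, completing a one-carbon homologation of the aldehyde.

Step 5
Reactants: 6 methyl 2-[2,4,6-tris(benzyloxy)-3-methylphenyl]acetate
Product: 8 triisopropyl[[3-[2,4,6-tris(benzyloxy)-3-methylphenyl]prop-1-yn-1-yl]oxy]silane, via lithium ynolate 7 (not isolated)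
Conditions: CH2Br2, lithium 2,2,6,6-tetramethylpiperidide, THF, −78 °C; 6; LiN(SiMe3)2; n-BuLi, −78 → 0 °C; i-Pr3SiCl, −78 °C → rt
Reagents that add atoms: dibromomethane BrCBr; chlorotriisopropylsilane CC(C)[Si](Cl)(C(C)C)C(C)C
Why: Kowalski ester homologation stopped at the ynolate stage, in which LiCHBr2 adds to the ester, the dibromo enolate undergoes bromine–lithium exchange and 1,2-shift of the arylmethyl group to give ynolate 7, and the bulky silyl chloride traps 7 on oxygen.

Step 6
Reactants: 8 triisopropyl[[3-[2,4,6-tris(benzyloxy)-3-methylphenyl]prop-1-yn-1-yl]oxy]silane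
Product: 9 2-[[2,4,6-tris(benzyloxy)-3-methylphenyl]methyl]-3-(triisopropylsilyloxy)cyclobut-2-en-1-one
Conditions: ketene (excess, gas), CH2Cl2, 0 °C → rt
Reagents that add atoms: ketene C=C=O
Why: [2+2] cycloaddition of an electron-rich siloxyalkyne to ketene, in which the nucleophilic arylmethyl-bearing alkyne carbon bonds to the ketene carbonyl carbon, so the arylmethyl group ends on C2, the siloxy group on C3 and C4 stays unsubstituted.

Step 7
Reactants: 10 2-chloro-1,1-dimethoxyethane
Product: 12 1-methoxypropyne, via sodium methoxyacetylide 11 (not isolated)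
Conditions: NaNH2 (3 equiv), liquid NH3, −40 °C; then MeI, −50 °C → reflux of NH3; fractional distillation, stored as a toluene solution
Reagents that add atoms: iodomethane CI
Why: Twofold base-induced elimination (methanol, then HCl) from the chloroacetal gives the sodium alkoxyacetylide 11, which is C-methylated in liquid ammonia, the standard preparation of 1-alkoxyalk-1-ynes.

Step 8
Reactants: 9 2-[[2,4,6-tris(benzyloxy)-3-methylphenyl]methyl]-3-(triisopropylsilyloxy)cyclobut-2-en-1-one; 12 1-methoxypropyne
Product: 17 3-methoxy-2-methyl-4-[[2,4,6-tris(benzyloxy)-3-methylphenyl]methyl]-5-(triisopropylsilyloxy)phenol, via vinylketene 13 (not isolated), via vinylcyclobutenone 14 (not isolated), via dienylketene 15 (not isolated), via cyclohexadienone 16 (not isolated)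
Conditions: 12 (3 equiv), toluene (0.05 M), sealed tube, 80 → 110 °C
Reagents that add atoms: none
Why: Danheiser benzannulation: 4π electrocyclic opening of 9 gives vinylketene 13, whose electrophilic ketene carbon is attacked by the methyl-bearing carbon of 12 in a [2+2] cycloaddition, giving 14 with methyl next to the carbonyl and methoxyl next to the benzylic carbon. A second 4π opening gives dienylketene 15, and ring A closes by thermal disrotatory 6π electrocyclisation (the C1–C2 bond) to dienone 16, which tautomerises to phenol 17. The closest precedent is the aromatic annulation of cyclobutenones with alkoxy- and siloxyalkynes. No stereocentre survives, since the quaternary carbon of racemic 14 becomes the aromatic C5. The step needs the regiochemistry of the [2+2] event, which is secured by the polarisation of the ynol ether (nucleophilic at the carbon remote from oxygen) against the ketene carbonyl carbon; excess alkyne and dilution should keep the new phenol from being acylated by 13.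

Step 9
Reactants: 17 3-methoxy-2-methyl-4-[[2,4,6-tris(benzyloxy)-3-methylphenyl]methyl]-5-(triisopropylsilyloxy)phenol
Product: 18 3-methoxy-2-methyl-4-[[2,4,6-tris(benzyloxy)-3-methylphenyl]methyl]-5-(triisopropylsilyloxy)phenyl butanoate
Conditions: butanoyl chloride, Et3N, DMAP (cat.), CH2Cl2, 0 °C
Reagents that add atoms: butanoyl chloride CCCC(Cl)=O
Why: DMAP-catalysed acyl transfer to the only free hydroxyl; the ester stores the butyryl group next to C1 and lowers the nucleophilicity of ring A for the next step.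

Step 10
Reactants: 18 3-methoxy-2-methyl-4-[[2,4,6-tris(benzyloxy)-3-methylphenyl]methyl]-5-(triisopropylsilyloxy)phenyl butanoate
Product: 19 4-[[3-acetyl-2,4,6-tris(benzyloxy)-5-methylphenyl]methyl]-3-methoxy-2-methyl-5-(triisopropylsilyloxy)phenyl butanoate
Conditions: Ac2O (1.5 equiv), Sc(OTf)3 (10 mol %), MeNO2, rt
Reagents that add atoms: acetic anhydride CC(=O)OC(C)=O
Why: Friedel–Crafts acylation under Sc(OTf)3 catalysis, expected at C5' of ring B (ortho to two benzyloxy groups and para to the third) and not at C1 of ring A, which is flanked by the acyloxy group and the bulky silyl ether; the aryl ester should not rearrange at room temperature.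

Step 11
Reactants: 19 4-[[3-acetyl-2,4,6-tris(benzyloxy)-5-methylphenyl]methyl]-3-methoxy-2-methyl-5-(triisopropylsilyloxy)phenyl butanoate
Product: 20 1-[3-[[3-acetyl-2,4,6-tris(benzyloxy)-5-methylphenyl]methyl]-6-hydroxy-4-methoxy-5-methyl-2-(triisopropylsilyloxy)phenyl]butan-1-one
Conditions: TiCl4 (2.5 equiv), CH2Cl2, −20 °C → rt; aqueous work-up
Reagents that add atoms: none
Why: Fries rearrangement, in which TiCl4 activates the aryl ester and the butyryl group moves to C1, the only unsubstituted carbon left on either electron-rich ring (the other ortho position and the para position are blocked), giving the chelated ortho-hydroxy ketone.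

Step 12
Reactants: 20 1-[3-[[3-acetyl-2,4,6-tris(benzyloxy)-5-methylphenyl]methyl]-6-hydroxy-4-methoxy-5-methyl-2-(triisopropylsilyloxy)phenyl]butan-1-one
Product: 21 1-[3-[[3-acetyl-2,4,6-tris(benzyloxy)-5-methylphenyl]methyl]-2,6-dihydroxy-4-methoxy-5-methylphenyl]butan-1-one
Conditions: Bu4NF, AcOH, THF, 0 °C
Reagents that add atoms: none
Why: Fluoride-induced cleavage of the aryl silyl ether, buffered with acetic acid so that no free polyphenolate is present; ketones, benzyl ethers and the methyl ether are inert.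

Step 13
Reactants: 21 1-[3-[[3-acetyl-2,4,6-tris(benzyloxy)-5-methylphenyl]methyl]-2,6-dihydroxy-4-methoxy-5-methylphenyl]butan-1-one
Product: 22 1-[3-[(3-acetyl-2,4,6-trihydroxy-5-methylphenyl)methyl]-2,6-dihydroxy-4-methoxy-5-methylphenyl]butan-1-one
Conditions: H2 (1 atm), 10% Pd on carbon, EtOAc–MeOH, rt
Reagents that add atoms: none
Why: Hydrogenolysis of the three benzyl ethers over palladium on carbon; the hydrogen-bonded aryl ketones and the diarylmethane bridge should not be reduced at 1 atm, and the neutral conditions spare the methylene bridge between the two phloroglucinol rings.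

Compound list
1 | 2-methylphloroglucinol (2-methylbenzene-1,3,5-triol) | Cc1c(O)cc(O)cc1O | starting material
2 | N-[(2,4,6-trihydroxy-3-methylphenyl)methylidene]-N-methylmethanaminium chloride | C[N+](C)=Cc1c(O)cc(O)c(C)c1O.[Cl-] | intermediate (not isolated)
3 | 2,4,6-trihydroxy-3-methylbenzaldehyde | Cc1c(O)cc(O)c(C=O)c1O | intermediate
4 | 2,4,6-tris(benzyloxy)-3-methylbenzaldehyde | Cc1c(OCc2ccccc2)cc(OCc2ccccc2)c(C=O)c1OCc1ccccc1 | intermediate
5 | 2-[[2,4,6-tris(benzyloxy)-3-methylphenyl]methylidene]-1,3-dithiane | Cc1c(OCc2ccccc2)cc(OCc2ccccc2)c(C=C2SCCCS2)c1OCc1ccccc1 | intermediate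
6 | methyl 2-[2,4,6-tris(benzyloxy)-3-methylphenyl]acetate | COC(=O)Cc1c(OCc2ccccc2)cc(OCc2ccccc2)c(C)c1OCc1ccccc1 | intermediate
7 | lithium 3-[2,4,6-tris(benzyloxy)-3-methylphenyl]prop-1-yn-1-olate | [Li]OC#CCc1c(OCc2ccccc2)cc(OCc2ccccc2)c(C)c1OCc1ccccc1 | intermediate (not isolated)
8 | triisopropyl[[3-[2,4,6-tris(benzyloxy)-3-methylphenyl]prop-1-yn-1-yl]oxy]silane | CC(C)[Si](OC#CCc1c(OCc2ccccc2)cc(OCc2ccccc2)c(C)c1OCc1ccccc1)(C(C)C)C(C)C | intermediate
9 | 2-[[2,4,6-tris(benzyloxy)-3-methylphenyl]methyl]-3-(triisopropylsilyloxy)cyclobut-2-en-1-one | CC(C)[Si](OC1=C(Cc2c(OCc3ccccc3)c(C)c(OCc3ccccc3)cc2OCc2ccccc2)C(=O)C1)(C(C)C)C(C)C | intermediate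
10 | 2-chloro-1,1-dimethoxyethane | COC(CCl)OC | starting material
11 | sodium methoxyethynide (sodium methoxyacetylide) | [Na]C#COC | intermediate (not isolated)
12 | 1-methoxypropyne | CC#COC | intermediate
13 | 2-[[2,4,6-tris(benzyloxy)-3-methylphenyl]methyl]-3-(triisopropylsilyloxy)buta-1,3-dien-1-one | C=C(O[Si](C(C)C)(C(C)C)C(C)C)C(Cc1c(OCc2ccccc2)c(C)c(OCc2ccccc2)cc1OCc1ccccc1)=C=O | intermediate (not isolated)
14 | 3-methoxy-2-methyl-4-[[2,4,6-tris(benzyloxy)-3-methylphenyl]methyl]-4-[1-(triisopropylsilyloxy)ethenyl]cyclobut-2-en-1-one (racemic) | COC1=C(C)C(=O)C1(Cc1c(OCc2ccccc2)c(C)c(OCc2ccccc2)cc1OCc1ccccc1)C(=C)O[Si](C(C)C)(C(C)C)C(C)C | intermediate (not isolated)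
15 | (3E)-3-methoxy-2-methyl-4-[[2,4,6-tris(benzyloxy)-3-methylphenyl]methyl]-5-(triisopropylsilyloxy)hexa-1,3,5-trien-1-one (ketene carbon and siloxyvinyl group cis) | CC(=C=O)/C(OC)=C(\C(=C)O[Si](C(C)C)(C(C)C)C(C)C)Cc1c(OCc2ccccc2)c(C)c(OCc2ccccc2)cc1OCc1ccccc1 | intermediate (not isolated)
16 | 3-methoxy-2-methyl-4-[[2,4,6-tris(benzyloxy)-3-methylphenyl]methyl]-5-(triisopropylsilyloxy)cyclohexa-2,4-dien-1-one | COC1=C(C)C(=O)CC(O[Si](C(C)C)(C(C)C)C(C)C)=C1Cc1c(OCc2ccccc2)c(C)c(OCc2ccccc2)cc1OCc1ccccc1 | intermediate (not isolated)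
17 | 3-methoxy-2-methyl-4-[[2,4,6-tris(benzyloxy)-3-methylphenyl]methyl]-5-(triisopropylsilyloxy)phenol | CC(C)[Si](Oc1cc(O)c(C)c(OC)c1Cc1c(OCc2ccccc2)c(C)c(OCc2ccccc2)cc1OCc1ccccc1)(C(C)C)C(C)C | intermediate
18 | 3-methoxy-2-methyl-4-[[2,4,6-tris(benzyloxy)-3-methylphenyl]methyl]-5-(triisopropylsilyloxy)phenyl butanoate | CCCC(=O)Oc1cc(O[Si](C(C)C)(C(C)C)C(C)C)c(Cc2c(OCc3ccccc3)c(C)c(OCc3ccccc3)cc2OCc2ccccc2)c(OC)c1C | intermediate
19 | 4-[[3-acetyl-2,4,6-tris(benzyloxy)-5-methylphenyl]methyl]-3-methoxy-2-methyl-5-(triisopropylsilyloxy)phenyl butanoate | CCCC(=O)Oc1cc(O[Si](C(C)C)(C(C)C)C(C)C)c(Cc2c(OCc3ccccc3)c(C)c(OCc3ccccc3)c(C(C)=O)c2OCc2ccccc2)c(OC)c1C | intermediate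
20 | 1-[3-[[3-acetyl-2,4,6-tris(benzyloxy)-5-methylphenyl]methyl]-6-hydroxy-4-methoxy-5-methyl-2-(triisopropylsilyloxy)phenyl]butan-1-one | CCCC(=O)c1c(O)c(C)c(OC)c(Cc2c(OCc3ccccc3)c(C)c(OCc3ccccc3)c(C(C)=O)c2OCc2ccccc2)c1O[Si](C(C)C)(C(C)C)C(C)C | intermediate
21 | 1-[3-[[3-acetyl-2,4,6-tris(benzyloxy)-5-methylphenyl]methyl]-2,6-dihydroxy-4-methoxy-5-methylphenyl]butan-1-one | CCCC(=O)c1c(O)c(C)c(OC)c(Cc2c(OCc3ccccc3)c(C)c(OCc3ccccc3)c(C(C)=O)c2OCc2ccccc2)c1O | intermediate
22 | 1-[3-[(3-acetyl-2,4,6-trihydroxy-5-methylphenyl)methyl]-2,6-dihydroxy-4-methoxy-5-methylphenyl]butan-1-one | CCCC(=O)c1c(O)c(C)c(OC)c(Cc2c(O)c(C)c(O)c(C(C)=O)c2O)c1O | target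

Total step count: 13. Longest linear sequence: 12 (steps 1–6 and 8–13; step 7 is a side branch).

Steps most likely to fail

Step 8. The vinylogous-ester stabilisation of 9 may delay the first ring opening until desilylation or ketene self-condensation takes over. The donor-substituted vinylketene may also add the ynol ether only slowly, and the new phenol may be acylated by the vinylketene. The fallback sets out from 1 and comes back to the route at 22; it makes the methylene bridge last by the classical union of two acylphloroglucinols. C-Acetylation of 1 (Ac2O, BF3·OEt2) should give 1-(2,4,6-trihydroxy-3-methylphenyl)ethan-1-one F1. Its Mannich reaction (aqueous CH2O, Me2NH, EtOH) at the only free ring carbon should give 1-[3-[(dimethylamino)methyl]-2,4,6-trihydroxy-5-methylphenyl]ethan-1-one F2. In parallel, C-butyrylation of 1 (butanoic acid, BF3·OEt2) should give 1-(2,4,6-trihydroxy-3-methylphenyl)butan-1-one F3. Methylation of its non-chelated hydroxyl para to the ketone (Me2SO4, 1 equiv, K2CO3, acetone) should give 1-(2,6-dihydroxy-4-methoxy-3-methylphenyl)butan-1-one F4 (aspidinol). Heating F2 and F4 together (dioxane, reflux) should release dimethylamine, and the ortho-quinone methide from F2 should alkylate the single free carbon of F4 to give 22.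

Step 5. Deprotonation at the benzylic α-position of 6 may outrun addition of the carbenoid to the ester carbonyl, and the ynolate may be silylated on carbon. The fallback sets out from 6 and comes back at 8; it reaches the same ynolate by oxidation of an acetylide. Reduction of 6 (i-Bu2AlH, toluene, −78 °C) should give 2-[2,4,6-tris(benzyloxy)-3-methylphenyl]acetaldehyde F5. Ohira–Bestmann homologation (dimethyl (1-diazo-2-oxopropyl)phosphonate, K2CO3, MeOH) should give 1,3,5-tris(benzyloxy)-2-methyl-4-(prop-2-yn-1-yl)benzene F6. Deprotonation (LiN(SiMe3)2, THF, −78 °C), oxidation of the lithium acetylide by t-BuOOLi to ynolate 7 and trapping by triisopropylsilyl triflate should give 8.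

Step 11. Under TiCl4 the benzyl ethers next to the ring B ketone or the silyl ether may be lost, or the ester may simply be cleaved without carbon–carbon bond formation at the crowded C1. The fallback sets out from 19 and comes back at 21; it replaces the intramolecular shift by an intermolecular C-acylation of the unmasked resorcinol ring. Removal of the butanoate (K2CO3, MeOH) and of the silyl ether (Bu4NF, THF) should give 1-[2,4,6-tris(benzyloxy)-3-[(2,4-dihydroxy-6-methoxy-5-methylphenyl)methyl]-5-methylphenyl]ethan-1-one F7. Hoesch reaction of F7 and butanenitrile (ZnCl2, HCl, Et2O, 0 °C) at the only open carbon, between the two hydroxyls, should give 1-[3-[[3-acetyl-2,4,6-tris(benzyloxy)-5-methylphenyl]methyl]-2,6-dihydroxy-4-methoxy-5-methylphenyl]butan-1-iminium chloride F8, which warm water should hydrolyse to 21.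

Further compounds
F1 | step 8 | 1-(2,4,6-trihydroxy-3-methylphenyl)ethan-1-one | CC(=O)c1c(O)cc(O)c(C)c1O
F2 | step 8 | 1-[3-[(dimethylamino)methyl]-2,4,6-trihydroxy-5-methylphenyl]ethan-1-one | CC(=O)c1c(O)c(C)c(O)c(CN(C)C)c1O
F3 | step 8 | 1-(2,4,6-trihydroxy-3-methylphenyl)butan-1-one | CCCC(=O)c1c(O)cc(O)c(C)c1O
F4 | step 8 | 1-(2,6-dihydroxy-4-methoxy-3-methylphenyl)butan-1-one (aspidinol) | CCCC(=O)c1c(O)cc(OC)c(C)c1O
F5 | step 5 | 2-[2,4,6-tris(benzyloxy)-3-methylphenyl]acetaldehyde | O=CCc1c(OCc2ccccc2)cc(OCc2ccccc2)c(C)c1OCc1ccccc1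
F6 | step 5 | 1,3,5-tris(benzyloxy)-2-methyl-4-(prop-2-yn-1-yl)benzene | C#CCc1c(OCc2ccccc2)cc(OCc2ccccc2)c(C)c1OCc1ccccc1
F7 | step 11 | 1-[2,4,6-tris(benzyloxy)-3-[(2,4-dihydroxy-6-methoxy-5-methylphenyl)methyl]-5-methylphenyl]ethan-1-one | CC(=O)c1c(OCc2ccccc2)c(C)c(OCc2ccccc2)c(Cc2c(O)cc(O)c(C)c2OC)c1OCc1ccccc1
F8 | step 11 | 1-[3-[[3-acetyl-2,4,6-tris(benzyloxy)-5-methylphenyl]methyl]-2,6-dihydroxy-4-methoxy-5-methylphenyl]butan-1-iminium chloride | CCCC(=[NH2+])c1c(O)c(C)c(OC)c(Cc2c(OCc3ccccc3)c(C)c(OCc3ccccc3)c(C(C)=O)c2OCc2ccccc2)c1O.[Cl-]
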